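The starting material is the limiting reagent of the winter flask: 250 mM of it faces 1700 mM of partner, and the question is how much has become product after 36 min. The charges, the earlier readings and the questions stand below.

| setting | noon | summer | dusk | dawn | winter |
|---|---|---|---|---|---|
| starting material | 250 mM | 750 mM | 250 mM | 250 mM | 250 mM |
| partner | 500 mM | 500 mM | 500 mM | 1000 mM | 1700 mM |
| free catalyst | 13.0 mM | 13.0 mM | 6.50 mM | 13.0 mM | 13.0 mM |
| time |  |  |  |  | 36 min |

| run | time / min | [product] / mM |
|---|---|---|
| noon run | 4.5 | 20.0 |
| noon run | 9.0 | 36.9 |
| noon run | 14 | 53.2 |
| noon run | 18 | 64.4 |
| noon run | 22 | 78.4 |
| noon run | 27 | 92.8 |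
| noon run | 32 | 104.3 |
| noon run | 36 | 108.2 |
| summer run | 4.5 | 54.2 |
| summer run | 9.0 | 105.1 |
| summer run | 14 | 154.1 |
| summer run | 18 | 177.0 |
| summer run | 22 | 206.8 |
| summer run | 27 | 236.6 |
| summer run | 32 | 260.8 |
| summer run | 36 | 279.3 |
| dusk run | 4.5 | 13.1 |
| dusk run | 9.0 | 21.5 |
| dusk run | 14 | 35.7 |
| dusk run | 18 | 37.8 |
| dusk run | 22 | 48.1 |
| dusk run | 27 | 57.1 |
| dusk run | 32 | 63.5 |
| dusk run | 36 | 70.8 |
| dawn run | 4.5 | 19.7 |
| dawn run | 9.0 | 42.6 |
| dawn run | 14 | 64.7 |
| dawn run | 18 | 74.6 |
| dawn run | 22 | 86.4 |
| dawn run | 27 | 101.9 |
| dawn run | 32 | 113.2 |
| dawn run | 36 | 127.9 |

(readings scatter by 2 mM)

- the exponent of [free catalyst] in the starting rate at the charge of the noon run (at the point where two percent of the starting material have become product)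
- the exponent of [starting material] in the starting rate at the charge of the noon run (at the point where two percent of the starting material have become product) (one fixed amount of product, the same in the runs compared)
- product in the winter run at 36 min, as a share of the starting material charged

- Overall: starting material + partner -> product, with free catalyst as catalyst.
- Constant volume, constant temperature.
- What is held in complexes is read along with the free species.
- "The second partner" is partner.
- An order is taken over about fifteen percent of the charge, up and down.

The reckoning that follows is this text's own, separate from the forecast, and it starts with a ledger of the dawn run, the earlier flask richest in partner. At 36 min in the dawn run, by the reading, the 250 mM of starting material charged has gone 127.9 mM to product, bound product counted, and 0.122 M remains, which closes the books. Partner is spent one for one, so c(partner) in the dawn run, bound partner counted, has fallen from 1000 mM to 0.872 M, a loss of 12.8%.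

The dawn run, with twice the partner of the noon run, reads 1.18 times the product of the noon run at that time. So this reckoning freezes c(partner), which treats the dawn run as pseudo-first-order in starting material. Its ledger gives 0.0199 /min for the frozen constant, defined as the natural logarithm of starting material charged over starting material left, divided by the elapsed time. The dawn reading at 18 min gives 0.0197 /min, so these two dawn readings agree on one constant within their scatter.

Carried unchanged into the winter flask, this constant predicts a share of 51.2% at 36 min. On that estimate the winter ledger reads 0.128 M of product and 0.122 M of starting material left, with c(partner), bound partner counted, at 92.5% of its charge.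

The forecast, made from the same runs, gives a catalyst order of 0.72, an order in starting material of 0.92 and a winter share of 56%, a share higher than this ledger's, reasoning that “partner dependence is saturating”.

The flask gives an order in starting material of 1.0, a winter share of 52.9% and a catalyst order of 0.96, and the forecast's catalyst order is lower than that.

    2 free catalyst ⇌ catalyst dimer, settled at all times (68.50 /M)
    free catalyst + starting material + partner → product + free catalyst (21.84 /M²/min)
    free catalyst + partner ⇌ idle catalyst-reagent complex, settled at all times (12.40 /M)
    free catalyst + product ⇌ catalyst-product complex, settled at all times (11.10 /M)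

Read from that share, the winter constant is 0.0209 /min, against 0.0199 /min at dawn, with 1.70 times the partner. The pairing of free catalyst with partner to the idle catalyst-reagent complex is the main reason that the winter share stands at 52.9%: without it that share is 98.6%. Carried to the noon run, the dawn constant puts product at a quarter of the charge at 14.5 min, but the noon run reaches that point at 16.1 min, and that same pairing holds the apparent partner order early in the noon run to 0.21, against 1.0 without it.

The earlier runs and the new flask stem from a simulated flask on assumed constants, and the scatter is random.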